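The numbers in the tables were computed from invented constants; noise was put on by code.

The target at the end of these runs comes from a starting material that the protic impurity can also consume, so the examination begins with what each catalyst has to work on.

| flask | starting material | protic impurity | catalyst | remark | time |
|---|---|---|---|---|---|
| zeta | 0.40 M | 5.8 mM | 8 mM | run made earlier |  |
| gamma | 0.40 M | 47 mM | 8 mM | run made earlier |  |
| west | 0.40 M | 4.00 mM | 8.0 mM |  | 20 h |
| south-west | 0.40 M | 8.00 mM | 8.0 mM |  | 20 h |
| south | 0.40 M | 15.0 mM | 8.0 mM |  | 20 h |
| north | 0.40 M | 30.0 mM | 8.0 mM |  | 20 h |

- zeta (time / h: target / %, starting material / %): 0.500: 2.1, 97.1; 1.50: 8.4, 90.3; 3.00: 14.4, 79.9; 4.00: 18.3, 74.1; 6.00: 22.5, 66.3; 8.00: 30.2, 58.5; 10.0: 33.5, 51.5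
- gamma (time / h: target / %, starting material / %): 1.33: 4.3, 83.7; 3.00: 14.8, 72.3; 4.00: 16.8, 67.7; 6.00: 22.7, 57.9; 8.00: 25.9, 52.6; 10.0: 32.6, 43.0

(readings scatter by 1 percentage point)

- steps that have been proposed: starting material + catalyst -> catalyst + target; starting material -> side product; starting material + protic impurity -> quenched substrate
- "hardly changes" means that all values lie within two and a half points (for a concentration: within two and a half percent of the largest)

- amount of target at the end, in percent of the starting material charged for west, south-west, south, north, in this order
- the shape of the row from first to last (falls, then rises / rises all the way / hardly changes / falls all the way / rises, then falls)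

**What does a flask offer its catalyst?** Count turnovers. The budget N, the starting material charged divided by the catalyst charged, is 50.0 turnovers per catalyst.

**What does the impurity cost?** If each impurity molecule takes one molecule of starting material, as the third proposed step says, it removes the toll τ, the impurity charged divided by the catalyst charged, from the budget. The toll is 0.500 turnovers in west and 3.75 in north.

**Is one-to-one read or merely assumed?** It can be read, roughly. At 10.0 h, target plus starting material fall short of the charge by 15 percentage points in zeta and 24 points in gamma. The difference between these two shortfalls, 9.4 points, stands beside a difference in τ/N of 10 points, and each reading carries a scatter of 1 point.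

**But gamma holds more impurity than catalyst. Is the catalyst not harmed?** The readings show no sign of it: target at 10.0 h is 32.6% in gamma and 33.5% in zeta. I therefore count the catalyst as intact, which makes the catalytic loss of starting material pseudo-first-order.

**What becomes of the material past the toll?** Let r be the starting material left at 10.0 h as a share of the unquenched charge. It reads 52.3% in zeta and 48.7% in gamma. Their product estimates the share surviving twice as long, 25.5%. Of the unquenched material that reacted, target took 71.2% in zeta and 72.0% in gamma, on average 71.6%. So 53.4% of the unquenched charge should be target at 20 h.

**Your row?** Multiplying by 1 − τ/N, I expect 52.9%, 52.3%, 51.4% and 49.4%, falling all the way, with a spread of 3.5 points that lies outside the margin for "hardly changes".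

The forecast, which differs from my row by 0.10 points in north, gave 53%, 52.4%, 51.5% and 49.5%, a shape that falls all the way, and held that “The quench is therefore fast, stoichiometric and finished early.”

The flasks give 53.3%, 52.8%, 51.9% and 49.9%, and the row falls all the way.

    starting material + catalyst → catalyst + target (k = 0.102 M⁻¹ min⁻¹)
    starting material → side product (k = 3.05 × 10⁻⁴ min⁻¹)
    starting material + protic impurity → quenched substrate (k = 0.0351 M⁻¹ min⁻¹)

In west, the protic impurity has a half-life of 1.3 h at 6.85 h, shorter than the 14 h of the starting material by the catalytic step alone with the other concentrations as charged. By 20.0 h, 0.010% of west's impurity charge is left. North's toll of 3.75 turnovers out of 50.0 is 7.50% of the charge, and its quenched substrate stands at 7.50% with catalyst at 100%. South's toll of 1.88 turnovers is 3.75% of the charge, and its quenched substrate stands at 3.75%.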